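## Analysis of the target

Betaethrin E is an achiral diaryl ether made of two benzene rings. Ring A is a methyl salicylate: C1 carries the methyl ester, C2 the free phenol, C4 a methyl group and C6 the ether oxygen. Ring B is a 1,2,4-trioxygenated benzyl alcohol: the benzylic carbon is on C1', the ether oxygen on C2', a free phenol on C3' and a methoxy group on C5', and the benzylic oxygen is esterified with palmitic acid. There is no stereocentre and no stereogenic double bond, so every problem is one of regiochemistry or chemoselectivity. The sensitive groups are the two different esters, two phenols of different acidity and an electron-rich, oxidisable ring B. The benzylic palmitate is open to hydrogenolysis and transesterification and, once an ortho phenol is free, to loss of carboxylate through an ortho-quinone methide. The ether oxygen is flanked by three ortho substituents (the ester on ring A, CH2O and OH on ring B), so coupling two finished rings would be hindered and would need base or metal conditions that the palmitate tolerates badly. The strategy rests on the pattern of ring A: C1, C2 and C3 with the ester on C1 are an acetoacetate unit, and C4 with its methyl group, C5 and C6 with the aryloxy group are a β-functionalised butenone. The bonds C1–C6 and C3–C4 are therefore the natural seams, and the ether oxygen can be attached to C6 while that carbon is still a strongly electrophilic vinylic centre.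

## Retrosynthetic reasoning

**20 from 19.** The last bond cut is the O–allyl bond on the ring B phenol. An allyl ether is chosen because it is removed by palladium-catalysed allyl transfer to an amine under neutral conditions. A benzyl ether would have to be hydrogenolysed next to a benzylic ester, and an acyl group could not be told apart from the palmitate. The forward step only has to leave two esters and a salicylate untouched.

**19 from 13 and 16.** Ring A is opened at C1–C6 and at C3–C4. This cut is preferred to the aryl–oxygen bond because the hindered ether linkage is then made while C6 is a chloride-bearing vinylic carbon. Each fragment can react in one way only. Ylide 16 supplies C1, C2, C3 and the ester, with a nucleophilic carbon at C1 and an ylide carbon at C3. Chloroenone 13 supplies C4 with its methyl group, C5 and C6, with an electrophilic carbon at C6 and a ketone at C4. The forward reaction must form C1–C6 by substitution of chloride, form C3=C4 by olefination and let the dienone aromatise. The gain is the whole of ring A with ester, phenol, methyl group and ether in their final positions.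

**13 from 8 and 12.** The vinylic C–O bond is cut to give the ring B phenol 8 and dichloroenone 12. One chloride of 12 is replaced by the phenol and the other is kept as the leaving group for the ring construction. The palmitate has to be in place before this step, because a free hydroxymethyl group next to the chlorovinyl ether would close onto it to give a benzodioxin.

**12 from 9 and 10; 16 from 14.** Both partners of the annulation are one step from bulk chemicals. Acylation of 10 by 9 followed by dehydrochlorination gives 12. Phosphorus alkylation of 14 and deprotonation gives 16.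

**8 from 6 and 7.** The benzylic ester bond is cut. The forward step must acylate the primary alcohol of 6 and not the neighbouring phenol. Lipase-catalysed acyl transfer from the enol ester 7 does this without base, which matters because the product is an ortho-hydroxybenzyl ester.

**6 from 5 from 4.** The bond between ring B and its benzylic carbon is traced to an ortho-formylation of phenol 4 followed by reduction. In 4 only one position ortho to the hydroxyl is free, so the new carbon can enter at one place only.

**4 from 2 from 1.** The phenolic oxygen of 4 is traced to the formyl group of 2 by aryl migration to oxygen, and the allyl ether to the phenol of 1. The aldehyde carbon of 1 must be para to the methoxy group, because it becomes the oxygen that later carries ring A. The original phenol, meta to the methoxy group, is the one that is allylated and ends as the free hydroxyl of ring B. With the formyl group meta to the methoxy group, the same sequence would put the allyl group on the wrong oxygen and the new carbon between hydroxyl and methoxy.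

## Alternatives that were turned down

**Alternative 1:** Ring B is built instead of ring A and is cut at C1'–C2' and C4'–C5'. In the forward key step the enolate of the aryloxyacetone A2 adds through its oxygen-bearing methylene to the β-carbon of the silyloxybutenoate A3, and the methyl ketone enolate then closes onto the ester. This gives the racemic trans cyclohexane-1,3-dione A1.
- For it: the ether bond comes from a plain O-alkylation of a ring A phenol with an α-halo ketone. Michael–Claisen closures to cyclohexane-1,3-diones are dependable. No ortho-hydroxybenzyl ester appears on the way.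
- Against it: the ring A carboxyl must travel as the free acid, because an ester ortho to the OCH2 carbanion would close to a benzofuranone. The enolate regiochemistry of A2 has to be controlled. Two stereocentres are made only to be destroyed. A1 must then be dehydrogenated without losing the α-aryloxy group, whose elimination would also give an aromatic ring. One of the two ring B oxygens must be methylated selectively. Esterification, debenzylation, desilylation and palmitoylation still follow.
- Comparison: on the ether bond itself this route is as strong as or stronger than the chosen one, and it avoids compound 8. The chosen strategy offers instead a ring B bought aromatic with its three oxygens differentiated from the start, and a key step whose product 19 is one step from the target.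

**Alternative 2:** Both rings are kept intact, and the C6–O bond and the C1–carboxyl bond of ring A are cut together. In the forward key step a fluoride source releases a 3-benzyloxy-5-methyl aryne from the silyl aryl triflate A5. The phenoxide of A6 adds at the aryne carbon remote from the benzyloxy group, and the aryl anion, now ortho to that group, is trapped by carbon dioxide A7 to give acid A4.
- For it: this is the most convergent plan. Two bonds form in one operation, and the regiochemistry is set reliably by the inductive effect of the 3-alkoxy group. On convergence it is stronger than the chosen strategy.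
- Against it: the aryl anion is easily protonated by adventitious water, by the solvent or by the phenol. A7 also ties up the phenoxide reversibly as a carbonate. A5 needs several steps of its own. A4 still requires esterification, removal of two benzyl ethers, desilylation and palmitoylation. Hydrogenolysis must precede palmitoylation, since a benzylic ester would not survive it, so the acylation would have to distinguish a primary alcohol from two free phenols at the very end.
- Comparison: the chosen strategy is less convergent but uses no aryne precursor, does not depend on a carboxylation outrunning protonation, and delivers ring A directly as the methyl ester with its free phenol.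

**Alternative 3:** Ring A is cut at C1–C2 and C5–C6. In the forward key step the dienyl silyl ketene acetal A10 adds to the aryloxypropiolate A9 in a Diels–Alder reaction. The adduct aromatises by loss of its methoxy group as the alcohol and gives salicylate A8.
- For it: the conditions are thermal and neutral. The polarised partners fix the regiochemistry, and the salicylate arrives with ester and phenol in place. On mildness of the ring-forming step it is at least equal to the chosen strategy.
- Against it: A9 is an ynol ether ester that must be made from a hindered, electron-rich phenol by a multistep sequence using strong base. Its aryloxy donor lowers its dienophilicity, so heating is needed, under which the moisture-sensitive A10 can decompose. A8 carries a benzyl ether and a silyl ether, so the endgame has the same conflict between hydrogenolysis and the benzylic ester as alternative 2.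
- Comparison: the chosen strategy uses the same oxidation level at C6 but as a stable β-chloro enone, made in one step from phenol 8 and dichloroenone 12. Its ylide partner 16 is a stable solid, and only one step follows the ring construction.

Key step: step 9

Assumption: compound 13 is drawn as the Z isomer (chlorine cis to the acetyl group). The E isomer would serve equally, because the geometry of this double bond is lost during the ring construction.

## Route

**Step 1**
Reactants: 1 2-hydroxy-4-methoxybenzaldehyde
Product: 2 2-(allyloxy)-4-methoxybenzaldehyde
Conditions: allyl bromide, K2CO3, DMF, 50 °C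
Reagents that add atoms: allyl bromide, C=CCBr
Why: Williamson ether synthesis; the chelated phenol is the only acidic site and its potassium salt should be alkylated cleanly by the allylic bromide.

**Step 2**
Reactants: 2 2-(allyloxy)-4-methoxybenzaldehyde
Product: 4 2-(allyloxy)-4-methoxyphenol, via aryl formate 3 (not isolated)
Conditions: mCPBA, CH2Cl2, 0 °C to rt; aq NaHCO3 wash; then K2CO3 (cat.), MeOH, rt
Reagents that add atoms: mCPBA (3-chloroperoxybenzoic acid), OOC(=O)c1cccc(Cl)c1
Why: Baeyer–Villiger (Dakin-type) oxidation; aryl migration is favoured by the ortho and para alkoxy groups, so the aldehyde should react well before the terminal alkene is epoxidised. The formate is methanolysed only after the peracid has been washed out, which protects the oxidisable phenol.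

**Step 3**
Reactants: 4 2-(allyloxy)-4-methoxyphenol
Product: 5 3-(allyloxy)-2-hydroxy-5-methoxybenzaldehyde
Conditions: MgCl2, Et3N, (CH2O)n, MeCN, reflux
Reagents that add atoms: paraformaldehyde (formaldehyde), C=O
Why: Magnesium-mediated ortho-formylation of a phenol; the magnesium phenoxide delivers formaldehyde to the ortho carbon and a second formaldehyde oxidises the benzylic alkoxide by hydride transfer. Only one position ortho to the hydroxyl is free, so a single regioisomer is possible.

**Step 4**
Reactants: 5 3-(allyloxy)-2-hydroxy-5-methoxybenzaldehyde
Product: 6 2-(allyloxy)-6-(hydroxymethyl)-4-methoxyphenol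
Conditions: NaBH4, MeOH–THF, 0 °C; aq NH4Cl
Reagents that add atoms: none
Why: Hydride reduction of an aromatic aldehyde; the allyl ether and the arene are inert, and the near-neutral quench avoids acid-induced self-condensation of the electron-rich ortho-hydroxybenzyl alcohol.

**Step 5**
Reactants: 6 2-(allyloxy)-6-(hydroxymethyl)-4-methoxyphenol; 7 vinyl palmitate (vinyl hexadecanoate)
Product: 8 3-(allyloxy)-2-hydroxy-5-methoxybenzyl palmitate
Conditions: immobilized Candida antarctica lipase B (Novozym 435), MTBE, 40 °C
Reagents that add atoms: none
Why: Lipase-catalysed transesterification; the enzyme acylates primary alcohols but not phenols, and tautomerisation of the released vinyl alcohol makes the transfer irreversible. The base-free, apolar medium should keep the ortho-hydroxybenzyl ester from ionising.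

**Step 6**
Reactants: 9 acetyl chloride; 10 1,1-dichloroethene
Product: 12 4,4-dichlorobut-3-en-2-one, via trichloroketone 11 (not isolated)
Conditions: AlCl3, CH2Cl2, 0 °C to rt; ice water; distillation (loss of HCl)
Reagents that add atoms: none
Why: Friedel–Crafts-type acylation of an alkene; the acylium ion adds to the CH2 terminus, chloride caps the dichloro-stabilised cation to give 11, and β-elimination of HCl then gives the conjugated dichloroenone.

**Step 7**
Reactants: 8 3-(allyloxy)-2-hydroxy-5-methoxybenzyl palmitate; 12 4,4-dichlorobut-3-en-2-one
Product: 13 3-(allyloxy)-2-[(Z)-1-chloro-3-oxobut-1-enyloxy]-5-methoxybenzyl palmitate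
Conditions: Et3N, CH2Cl2, −20 to 0 °C, slight excess of 12
Reagents that add atoms: none
Why: Nucleophilic vinylic substitution by addition–elimination, as known for β,β-dichlorovinyl ketones with phenols. The push–pull product is far less electrophilic than 12, so the second chloride should stay, and the weak amine base at low temperature keeps the concentration of free phenoxide, and with it the loss of palmitate, low.

**Step 8**
Reactants: 14 methyl 4-chloroacetoacetate
Product: 16 methyl 3-oxo-4-(triphenylphosphoranylidene)butanoate, via phosphonium chloride 15 (not isolated)
Conditions: PPh3, toluene, rt; then aq Na2CO3, CH2Cl2, rt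
Reagents that add atoms: triphenylphosphine, c1ccc(cc1)P(c1ccccc1)c1ccccc1
Why: SN2 alkylation of the phosphine by the α-chloro ketone followed by deprotonation; the acyl-stabilised ylide is a stable, isolable solid.

**Step 9**
Reactants: 16 methyl 3-oxo-4-(triphenylphosphoranylidene)butanoate; 13 3-(allyloxy)-2-[(Z)-1-chloro-3-oxobut-1-enyloxy]-5-methoxybenzyl palmitate
Product: 19 methyl 6-[2-(allyloxy)-4-methoxy-6-(palmitoyloxymethyl)phenoxy]-2-hydroxy-4-methylbenzoate, via substitution adduct 17 (not isolated), via cyclohexadienone 18 (not isolated)
Conditions: NaH (2.1 equiv), THF, 0 °C to rt; then AcOH (1.1 equiv), toluene, 110 °C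
Reagents that add atoms: none
Why: Proposed new method: the sodium enolate of 16 should add through its C2 methylene to the chlorine-bearing carbon of 13, the resulting enolate should expel chloride, and the acyl ylide should then olefinate the methyl ketone in the same molecule; the closest known reaction type is the conjugate addition–intramolecular Wittig [3+3] annulation of this ylide with enones and enals, taken together with the known stepwise substitution of β,β-dichlorovinyl ketones by oxygen and carbon nucleophiles. The second equivalent of NaH deprotonates adduct 17, whose tricarbonyl methine is more acidic than the methylene of 16, so the substitution should not stall at half conversion, and AcOH then returns neutral 17 for the closure. Ring A closes by 6-exo-trig attack of the ylide carbon C3 on the ketone carbon C4, the oxaphosphetane collapses with loss of Ph3PO to the C3=C4 bond, and cyclohexadienone 18 tautomerises to the phenol, which makes the sequence irreversible. No stereocentre is set, since C1 of 18 is a transient racemic centre that becomes sp2 on aromatisation. Three selectivities are needed. Chloride and not the aryloxide must leave the tetrahedral intermediate, which the far lower basicity of chloride secures. Carbon C2 and not the ylide carbon or an enolate oxygen must attack, which matches the known site of alkylation and conjugate addition of this enolate. Only the ylide carbon and the ketone can olefinate, so a single fold is possible without the ambiguity of an aldol closure, and the push–pull C5=C6 bond of 17 should rotate easily enough for either geometric isomer of 13 to reach the closing conformation.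

**Step 10**
Reactants: 19 methyl 6-[2-(allyloxy)-4-methoxy-6-(palmitoyloxymethyl)phenoxy]-2-hydroxy-4-methylbenzoate
Product: 20 betaethrin E, methyl 2-hydroxy-6-[2-hydroxy-4-methoxy-6-(palmitoyloxymethyl)phenoxy]-4-methylbenzoate
Conditions: Pd(PPh3)4 (cat.), morpholine, THF, rt
Reagents that add atoms: none
Why: Tsuji–Trost-type deallylation; zerovalent palladium ionises the aryl allyl ether to a π-allyl complex that morpholine captures irreversibly. Both esters and the salicylate are inert at room temperature under these neutral conditions.

## Compound list

1 | 2-hydroxy-4-methoxybenzaldehyde | COc1ccc(C=O)c(O)c1 | starting material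
2 | 2-(allyloxy)-4-methoxybenzaldehyde | C=CCOc1cc(OC)ccc1C=O | intermediate
3 | 2-(allyloxy)-4-methoxyphenyl formate | C=CCOc1cc(OC)ccc1OC=O | intermediate (not isolated)
4 | 2-(allyloxy)-4-methoxyphenol | C=CCOc1cc(OC)ccc1O | intermediate
5 | 3-(allyloxy)-2-hydroxy-5-methoxybenzaldehyde | C=CCOc1cc(OC)cc(C=O)c1O | intermediate
6 | 2-(allyloxy)-6-(hydroxymethyl)-4-methoxyphenol | C=CCOc1cc(OC)cc(CO)c1O | intermediate
7 | vinyl palmitate (vinyl hexadecanoate) | CCCCCCCCCCCCCCCC(=O)OC=C | starting material
8 | 3-(allyloxy)-2-hydroxy-5-methoxybenzyl palmitate | CCCCCCCCCCCCCCCC(=O)OCc1cc(OC)cc(OCC=C)c1O | intermediate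
9 | acetyl chloride | CC(=O)Cl | starting material
10 | 1,1-dichloroethene | C=C(Cl)Cl | starting material
11 | 4,4,4-trichlorobutan-2-one | CC(=O)CC(Cl)(Cl)Cl | intermediate (not isolated)
12 | 4,4-dichlorobut-3-en-2-one | CC(=O)C=C(Cl)Cl | intermediate
13 | 3-(allyloxy)-2-[(Z)-1-chloro-3-oxobut-1-enyloxy]-5-methoxybenzyl palmitate | CCCCCCCCCCCCCCCC(=O)OCc1cc(OC)cc(OCC=C)c1O/C(Cl)=C/C(C)=O | intermediate
14 | methyl 4-chloroacetoacetate (methyl 4-chloro-3-oxobutanoate) | COC(=O)CC(=O)CCl | starting material
15 | (4-methoxy-2,4-dioxobutyl)triphenylphosphonium chloride | COC(=O)CC(=O)C[P+](c1ccccc1)(c1ccccc1)c1ccccc1.[Cl-] | intermediate (not isolated)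
16 | methyl 3-oxo-4-(triphenylphosphoranylidene)butanoate | COC(=O)CC(=O)C=P(c1ccccc1)(c1ccccc1)c1ccccc1 | intermediate
17 | methyl 2-{(E)-1-[2-(allyloxy)-4-methoxy-6-(palmitoyloxymethyl)phenoxy]-3-oxobut-1-enyl}-3-oxo-4-(triphenylphosphoranylidene)butanoate (racemic; neutral form shown, present as its sodium enolate until acidified) | CCCCCCCCCCCCCCCC(=O)OCc1cc(OC)cc(OCC=C)c1O/C(=C/C(C)=O)C(C(=O)OC)C(=O)C=P(c1ccccc1)(c1ccccc1)c1ccccc1 | intermediate (not isolated)
18 | methyl 2-[2-(allyloxy)-4-methoxy-6-(palmitoyloxymethyl)phenoxy]-4-methyl-6-oxocyclohexa-2,4-diene-1-carboxylate (racemic) | CCCCCCCCCCCCCCCC(=O)OCc1cc(OC)cc(OCC=C)c1OC1=CC(C)=CC(=O)C1C(=O)OC | intermediate (not isolated)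
19 | methyl 6-[2-(allyloxy)-4-methoxy-6-(palmitoyloxymethyl)phenoxy]-2-hydroxy-4-methylbenzoate | CCCCCCCCCCCCCCCC(=O)OCc1cc(OC)cc(OCC=C)c1Oc1cc(C)cc(O)c1C(=O)OC | intermediate
20 | betaethrin E, methyl 2-hydroxy-6-[2-hydroxy-4-methoxy-6-(palmitoyloxymethyl)phenoxy]-4-methylbenzoate | CCCCCCCCCCCCCCCC(=O)OCc1cc(OC)cc(O)c1Oc1cc(C)cc(O)c1C(=O)OC | target

## Step count and least certain steps

Total step count: 10. Longest linear sequence: 8 steps (steps 1, 2, 3, 4, 5, 7, 9, 10, from compound 1). Steps 6 and 8 are one-step side branches.

**Step 9 (key step).**
- What may go wrong: the substitution may stall through proton transfer from the acidic adduct to unreacted enolate. The stabilised ylide may fail to olefinate the ketone, which is deactivated as a vinylogous ester. The delocalised anion may be consumed by attack through oxygen or by a second substitution in which aryloxide is displaced.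
- Fallback (known reactions only; sets out from 6 and rejoins at 20): the primary alcohol of 6 is silylated selectively (TBSCl, imidazole, CH2Cl2, 0 °C) to give 2-(allyloxy)-6-[(tert-butyldimethylsilyloxy)methyl]-4-methoxyphenol F1. Its potassium phenoxide (K2CO3, DMF, 80 °C) displaces one fluoride of commercial 2,6-difluoro-4-methylbenzaldehyde (Cc1cc(F)c(C=O)c(F)c1) by nucleophilic aromatic substitution ortho to the formyl group. This gives 2-[2-(allyloxy)-6-(tert-butyldimethylsilyloxymethyl)-4-methoxyphenoxy]-6-fluoro-4-methylbenzaldehyde F2. Sodium allyloxide (allyl alcohol, NaH, THF) replaces the second fluoride and gives 2-(allyloxy)-6-[2-(allyloxy)-6-(tert-butyldimethylsilyloxymethyl)-4-methoxyphenoxy]-4-methylbenzaldehyde F3. Pinnick oxidation (NaClO2, NaH2PO4, 2-methylbut-2-ene, t-BuOH–water) gives 2-(allyloxy)-6-[2-(allyloxy)-6-(tert-butyldimethylsilyloxymethyl)-4-methoxyphenoxy]-4-methylbenzoic acid F4. Alkylation with MeI and K2CO3 in DMF gives methyl 2-(allyloxy)-6-[2-(allyloxy)-6-(tert-butyldimethylsilyloxymethyl)-4-methoxyphenoxy]-4-methylbenzoate F5. Desilylation with Bu4NF in THF gives methyl 2-(allyloxy)-6-[2-(allyloxy)-6-(hydroxymethyl)-4-methoxyphenoxy]-4-methylbenzoate F6. Palmitoyl chloride and pyridine give methyl 2-(allyloxy)-6-[2-(allyloxy)-4-methoxy-6-(palmitoyloxymethyl)phenoxy]-4-methylbenzoate F7. Pd(PPh3)4 and morpholine then remove both allyl ethers to give 20.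

**Step 7.**
- What may go wrong: the ortho-acyloxymethyl phenoxide may lose palmitate through an ortho-quinone methide before it is captured by 12, because the electron-rich ring assists that ionisation. Over-substitution of the second chloride is a lesser risk.
- Fallback (sets out from 6 and rejoins at 19): the benzylic oxygen is carried as a silyl ether through the ring construction and acylated afterwards. 2-(Allyloxy)-6-[(tert-butyldimethylsilyloxy)methyl]-4-methoxyphenol F1 reacts with 12 (Et3N, CH2Cl2) to give (Z)-4-[2-(allyloxy)-6-(tert-butyldimethylsilyloxymethyl)-4-methoxyphenoxy]-4-chlorobut-3-en-2-one F8. Annulation with 16 under the conditions of step 9 gives methyl 6-[2-(allyloxy)-6-(tert-butyldimethylsilyloxymethyl)-4-methoxyphenoxy]-2-hydroxy-4-methylbenzoate F9. HF·pyridine in THF gives methyl 6-[2-(allyloxy)-6-(hydroxymethyl)-4-methoxyphenoxy]-2-hydroxy-4-methylbenzoate F10. Palmitoyl chloride and pyridine at 0 °C acylate its primary alcohol in preference to the hydrogen-bonded salicylate hydroxyl and give 19.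

**Step 5.**
- What may go wrong: acyl transfer may be slow because of the ortho substituent next to the hydroxymethyl group. The product may ionise to an ortho-quinone methide on prolonged contact with the support or with traces of water.
- Fallback (sets out from 6 and rejoins at 8): Mitsunobu esterification with palmitic acid, PPh3 and DIAD in THF at 0 °C. The alcohol is activated instead of the acyl group, and the carboxylic acid, being far more acidic than the phenol, is the nucleophile. No new intermediate is made.

**Step 3.**
- What may go wrong: chelation of magnesium by the neighbouring allyloxy oxygen may slow the formylation, and the hydroxymethyl intermediate may condense with a second phenol to a diarylmethane.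
- Fallback (sets out from 4 and rejoins at 6, bypassing 5 and step 4): boronate-templated ortho-hydroxymethylation. Phenol 4, PhB(OH)2 and paraformaldehyde with catalytic propionic acid in refluxing toluene give 8-(allyloxy)-6-methoxy-2-phenyl-4H-1,3,2-benzodioxaborinine F11. Exchange with propane-1,3-diol releases 6.

## Further compounds

F1 | step 9 | 2-(allyloxy)-6-[(tert-butyldimethylsilyloxy)methyl]-4-methoxyphenol | CC(C)(C)[Si](C)(C)OCc1cc(OC)cc(OCC=C)c1O
F2 | step 9 | 2-[2-(allyloxy)-6-(tert-butyldimethylsilyloxymethyl)-4-methoxyphenoxy]-6-fluoro-4-methylbenzaldehyde | CC(C)(C)[Si](C)(C)OCc1cc(OC)cc(OCC=C)c1Oc1cc(C)cc(F)c1C=O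
F3 | step 9 | 2-(allyloxy)-6-[2-(allyloxy)-6-(tert-butyldimethylsilyloxymethyl)-4-methoxyphenoxy]-4-methylbenzaldehyde | CC(C)(C)[Si](C)(C)OCc1cc(OC)cc(OCC=C)c1Oc1cc(C)cc(OCC=C)c1C=O
F4 | step 9 | 2-(allyloxy)-6-[2-(allyloxy)-6-(tert-butyldimethylsilyloxymethyl)-4-methoxyphenoxy]-4-methylbenzoic acid | CC(C)(C)[Si](C)(C)OCc1cc(OC)cc(OCC=C)c1Oc1cc(C)cc(OCC=C)c1C(=O)O
F5 | step 9 | methyl 2-(allyloxy)-6-[2-(allyloxy)-6-(tert-butyldimethylsilyloxymethyl)-4-methoxyphenoxy]-4-methylbenzoate | CC(C)(C)[Si](C)(C)OCc1cc(OC)cc(OCC=C)c1Oc1cc(C)cc(OCC=C)c1C(=O)OC
F6 | step 9 | methyl 2-(allyloxy)-6-[2-(allyloxy)-6-(hydroxymethyl)-4-methoxyphenoxy]-4-methylbenzoate | OCc1cc(OC)cc(OCC=C)c1Oc1cc(C)cc(OCC=C)c1C(=O)OC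
F7 | step 9 | methyl 2-(allyloxy)-6-[2-(allyloxy)-4-methoxy-6-(palmitoyloxymethyl)phenoxy]-4-methylbenzoate | CCCCCCCCCCCCCCCC(=O)OCc1cc(OC)cc(OCC=C)c1Oc1cc(C)cc(OCC=C)c1C(=O)OC
F8 | step 7 | (Z)-4-[2-(allyloxy)-6-(tert-butyldimethylsilyloxymethyl)-4-methoxyphenoxy]-4-chlorobut-3-en-2-one | CC(C)(C)[Si](C)(C)OCc1cc(OC)cc(OCC=C)c1O/C(Cl)=C/C(C)=O
F9 | step 7 | methyl 6-[2-(allyloxy)-6-(tert-butyldimethylsilyloxymethyl)-4-methoxyphenoxy]-2-hydroxy-4-methylbenzoate | CC(C)(C)[Si](C)(C)OCc1cc(OC)cc(OCC=C)c1Oc1cc(C)cc(O)c1C(=O)OC
F10 | step 7 | methyl 6-[2-(allyloxy)-6-(hydroxymethyl)-4-methoxyphenoxy]-2-hydroxy-4-methylbenzoate | OCc1cc(OC)cc(OCC=C)c1Oc1cc(C)cc(O)c1C(=O)OC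
F0 | step 5 | none | none
F11 | step 3 | 8-(allyloxy)-6-methoxy-2-phenyl-4H-1,3,2-benzodioxaborinine | C=CCOc1cc(OC)cc2COB(c3ccccc3)Oc12
A1 | alternative 1 | racemic trans-2-(benzyloxy)-6-[2,4-dioxo-6-(tert-butyldimethylsilyloxymethyl)cyclohexyloxy]-4-methylbenzoic acid | O=C1CC(=O)[C@@H](Oc2cc(C)cc(OCc3ccccc3)c2C(=O)O)[C@H](CO[Si](C)(C)C(C)(C)C)C1
A2 | alternative 1 | 2-(benzyloxy)-4-methyl-6-(2-oxopropoxy)benzoic acid | CC(=O)COc1cc(C)cc(OCc2ccccc2)c1C(=O)O
A3 | alternative 1 | methyl (E)-4-(tert-butyldimethylsilyloxy)but-2-enoate | COC(=O)/C=C/CO[Si](C)(C)C(C)(C)C
A4 | alternative 2 | 2-(benzyloxy)-6-[2-(benzyloxy)-4-methoxy-6-(tert-butyldimethylsilyloxymethyl)phenoxy]-4-methylbenzoic acid | Cc1cc(OCc2ccccc2)c(C(=O)O)c(Oc2c(CO[Si](C)(C)C(C)(C)C)cc(OC)cc2OCc2ccccc2)c1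
A5 | alternative 2 | 3-(benzyloxy)-5-methyl-2-(trimethylsilyl)phenyl trifluoromethanesulfonate | Cc1cc(OCc2ccccc2)c([Si](C)(C)C)c(OS(=O)(=O)C(F)(F)F)c1
A6 | alternative 2 | 2-(benzyloxy)-6-[(tert-butyldimethylsilyloxy)methyl]-4-methoxyphenol | CC(C)(C)[Si](C)(C)OCc1cc(OC)cc(OCc2ccccc2)c1O
A7 | alternative 2 | carbon dioxide | O=C=O
A8 | alternative 3 | methyl 6-[2-(benzyloxy)-4-methoxy-6-(tert-butyldimethylsilyloxymethyl)phenoxy]-2-hydroxy-4-methylbenzoate | COC(=O)c1c(O)cc(C)cc1Oc1c(CO[Si](C)(C)C(C)(C)C)cc(OC)cc1OCc1ccccc1
A9 | alternative 3 | methyl 3-[2-(benzyloxy)-4-methoxy-6-(tert-butyldimethylsilyloxymethyl)phenoxy]prop-2-ynoate | COC(=O)C#COc1c(CO[Si](C)(C)C(C)(C)C)cc(OC)cc1OCc1ccccc1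
A10 | alternative 3 | 1-methoxy-3-methyl-1-(trimethylsilyloxy)buta-1,3-diene (mixture of geometric isomers) | C=C(C)C=C(OC)O[Si](C)(C)C
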